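Readings and results are calculated with constants of no real substance; noise was put on by code.

The ratio of reagent to starting material charged, 90.0% for the flask, is its turnover ceiling: if each reagent turns over one starting material, conversion stops there, with reagent the limiting reagent. The runs read that way. Maple, with a ceiling of 57.9%, still shows 43% starting material at 8.00 h, while birch, charged with more reagent than starting material, is down to 3% at 2.00 h.

all flasks: starting material 0.19 M
- maple: reagent 0.11 M; run made earlier
- birch: reagent 0.26 M; run made earlier
- flask: reagent 0.171 M; time 12 h

- maple (time / h: starting material / %, product / %): 0.500: 55, 50; 1.33: 48, 54; 3.00: 45, 58; 8.00: 43, 55
- birch (time / h: starting material / %, product / %): 2.00: 3, 96; 4.00: 0, 98; 5.00: 0, 101; 8.00: 1, 97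

(each reading ± 2 percentage points)

- which holds at 12 h: what has brought the reaction to rest, or that it has not come to rest (the reagent has run out first / all of the starting material has reacted / forward and back rates have come level / it is still moving)
- conversion of starting material at 12 h
- amount of product at 12 h, in percent of the starting material charged

- the numbers in the tables scatter by 2 percentage points (one standard deviation)
- a reading or a percentage of product counts all its forms, free or not
- the reaction counts as stopped when no species that holds the starting material changes by six tenths of a point or more over the second half of the time

The ceiling bounds the flask from above. My own floor comes from maple read at its worst: two standard deviations more starting material give a conversion of 53.0%. Product over the two leftovers, all as fractions of the starting charge, is then 23.0. Held at that value, the flask's ceiling gives 76.1%. So this reckoning brackets the flask between 76.1% and 90.0%, and the flask's 12 h is longer than birch's 2.00 h.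

The forecast says forward and back rates have come level, with conversion 88% and product 88%, inside that bracket and just under the ceiling, since near stoichiometry “that leaves a few points unreacted”.

The flask gives forward and back rates have come level, with conversion 84.9% and product 84.9%.

    starting material + reagent ⇌ product (K = 9.80 M⁻¹, k = 0.430 M⁻¹ min⁻¹)
    crystals ⇌ product, rate k2*(cs2 - [product]) while solid is left; crystals form when [product] > cs2 (solubility = 2.70 mM, k = 6.50 min⁻¹)

The flask stops 5.1 percentage points under its ceiling and inside the bracket, and its state of rest is the one the forecast named. Starting material stands at 15.1% after 6.00 h and at 15.1% after 12.0 h, with 5.6% of the reagent's own charge left. Crystals in the flask hold 83.5% of the starting charge, counted in the product. A neighbour charged with 0.76 M of starting material has a ceiling of 22.5%. That neighbour gives a conversion of 22.4%, with its reagent down to 0.273% of its own charge.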